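**Retrosynthetic overview**

1. Target 15 ⇐ 14 (hydrogenolysis of the C5–O benzyl ether) ⇐ 13 (acetylation of C2–OH and C2′–OH together) ⇐ 12 (MOM removal); side chain numbered C1′ (benzylic) to C13′.
2. Key disconnection C3′–C4′, made together with C1′–C2′ and the C2′–O bond: 12 ⇐ benzylic boronate 8 + vinyllithium + 1-iododecane 9, by an enantioselective Ni-catalysed three-component conjunctive coupling followed by C–B oxidation.
3. Enabling feature: the carbinol carbon C2′ lies between two methylene groups (benzylic C1′H2 on ring carbon C1 and chain C3′H2). C2′–C3′ therefore maps onto a vinyl group on boron, boron stands in for the C2′ oxygen, C1′ migrates from B to C2′ and the decyl group enters at C3′.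
4. 8 ⇐ benzylic bromide 7 ⇐ aldehyde 5 ⇐ o-vanillin 1. Elbs para-hydroxylation puts oxygen on C5, the chelated 2-OH lets the 5-OH be benzylated alone, and C2–OH is then masked as MOM; this differentiation is what later gives OAc at C2/C2′ and free OH at C5.
5. Rings: the benzene ring is the only ring and comes intact from 1; no ring is formed or opened.

Key step: step 7

Remark: vinyllithium is taken as a titrated, halide-free ether solution; which enantiomer of the Pybox ligand gives the (R)-boronate with a benzylic migrating group is not known and has to be fixed in the first trial (Mosher ester analysis of 12).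

**Route**

Step 1
Reactants: 1 2-hydroxy-3-methoxybenzaldehyde (o-vanillin)
Product: 3 2,5-dihydroxy-3-methoxybenzaldehyde, via potassium aryl sulfate 2 (not isolated)
Conditions: K2S2O8, aq NaOH, 15–20 °C, N2; acidify, extract unreacted 1; then aq HCl, 80 °C
Reagents that add atoms: potassium peroxodisulfate, [K+].[K+].[O-]S(=O)(=O)OOS(=O)(=O)[O-]
Why: Elbs persulfate oxidation, in which the phenoxide attacks the peroxide O–O bond through C5 (para to the OH, both ortho positions being substituted) and the resulting aryl sulfate is hydrolysed by acid to the hydroquinone.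

Step 2
Reactants: 3 2,5-dihydroxy-3-methoxybenzaldehyde
Product: 4 5-(benzyloxy)-2-hydroxy-3-methoxybenzaldehyde
Conditions: BnBr (1.05 equiv), NaHCO3, KI (cat.), MeCN, 60 °C, N2
Reagents that add atoms: benzyl bromide, BrCc1ccccc1
Why: Williamson etherification that should select the 5-OH, because the 2-OH is hydrogen-bonded to the aldehyde and its phenoxide is a poor nucleophile under weak base.

Step 3
Reactants: 4 5-(benzyloxy)-2-hydroxy-3-methoxybenzaldehyde
Product: 5 5-(benzyloxy)-3-methoxy-2-(methoxymethoxy)benzaldehyde
Conditions: MOMCl, i-Pr2NEt, CH2Cl2, 0 °C → reflux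
Reagents that add atoms: chloromethyl methyl ether, COCCl
Why: O-alkylation of the remaining phenol with a reactive α-chloro ether (MOM protection), giving an acetal that tolerates organolithium, nickel and alkaline peroxide and is later removed by acid without touching the benzyl ether.

Step 4
Reactants: 5 5-(benzyloxy)-3-methoxy-2-(methoxymethoxy)benzaldehyde
Product: 6 [5-(benzyloxy)-3-methoxy-2-(methoxymethoxy)phenyl]methanol
Conditions: NaBH4, MeOH/THF, 0 °C
Reagents that add atoms: none
Why: Borohydride reduction of the aldehyde to the benzylic alcohol, with both ethers inert.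

Step 5
Reactants: 6 [5-(benzyloxy)-3-methoxy-2-(methoxymethoxy)phenyl]methanol
Product: 7 5-(benzyloxy)-1-(bromomethyl)-3-methoxy-2-(methoxymethoxy)benzene
Conditions: CBr4, PPh3, CH2Cl2, 0 °C; used without storage
Reagents that add atoms: carbon tetrabromide, BrC(Br)(Br)Br
Why: Appel reaction, which converts the benzylic alcohol to the bromide under essentially neutral conditions so that the MOM acetal should survive.

Step 6
Reactants: 7 5-(benzyloxy)-1-(bromomethyl)-3-methoxy-2-(methoxymethoxy)benzene
Product: 8 2-{[5-(benzyloxy)-3-methoxy-2-(methoxymethoxy)phenyl]methyl}-4,4,5,5-tetramethyl-1,3,2-dioxaborolane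
Conditions: B2pin2, Pd2(dba)3 (cat.), P(4-MeOC6H4)3, KOAc, toluene, 50 °C
Reagents that add atoms: bis(pinacolato)diboron, CC1(C)OB(OC1(C)C)B1OC(C)(C)C(C)(C)O1
Why: Miyaura borylation of a benzylic halide (oxidative addition, acetate-assisted transmetalation with the diboron, reductive elimination).

Step 7
Reactants: 8 2-{[5-(benzyloxy)-3-methoxy-2-(methoxymethoxy)phenyl]methyl}-4,4,5,5-tetramethyl-1,3,2-dioxaborolane; 9 1-iododecane
Product: 12 (2R)-1-[5-(benzyloxy)-3-methoxy-2-(methoxymethoxy)phenyl]tridecan-2-ol, via lithium vinylboronate complex 10 (not isolated), via secondary pinacol boronic ester 11 (not isolated)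
Conditions: vinyllithium (1.0 equiv), Et2O, −78 → 0 °C; solvent switch; NiBr2·glyme (10 mol %), chiral Pybox ligand (12 mol %), 9, THF/DMSO, rt; then 3 M NaOH, 30% H2O2, 0 °C → rt
Reagents that add atoms: vinyllithium, [Li]C=C; hydrogen peroxide, OO
Why: Proposed new method: vinyllithium adds to the boron of 8 to give the tetracoordinate vinylboronate 10, and a chiral Pybox–Ni catalyst that has taken up the decyl group of 9 (iodine abstraction, then radical capture at nickel) binds the vinyl π bond of 10 and triggers a 1,2-metalate shift of the benzylic carbon C1′ from boron to the internal vinyl carbon C2′ anti to nickel, after which C(sp3)–C(sp3) reductive elimination joins the terminal vinyl carbon C3′ to C4′ of the decyl chain and gives boronic ester 11. The closest known reaction type is the Ni/Pybox-catalysed enantioselective conjunctive cross-coupling of vinylboron ate complexes carrying aryl migrating groups with unactivated primary alkyl iodides; what goes beyond it is the benzylic, ortho-oxygenated migrating group, which should shift readily because benzyl is a good 1,2-migrating group in boronate rearrangements. No ring is closed. The C2′ stereocentre is set in the metalate shift by the enantioface of the vinyl group that the chiral nickel complex binds (ligand control, no substrate bias), and the alkaline peroxide oxidation in the same flask replaces boron by oxygen with retention to give (R)-12. The step needs conjunctive coupling to win over direct transfer of vinyl or benzyl from boron to nickel and over β-hydride loss from decyl–nickel: the pinacolato borate is coordinatively saturated and transmetalates slowly, the pinacol oxygens do not migrate, and the tridentate ligand leaves no cis site for β-hydride elimination. In one operation the step therefore forms C1′–C2′ and C3′–C4′, sets the only stereocentre and installs the C2′ oxygen.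

Step 8
Reactants: 12 (2R)-1-[5-(benzyloxy)-3-methoxy-2-(methoxymethoxy)phenyl]tridecan-2-ol
Product: 13 4-(benzyloxy)-2-[(2R)-2-hydroxytridecyl]-6-methoxyphenol
Conditions: conc. HCl (cat.), MeOH, 45 °C, N2; used directly
Reagents that add atoms: none
Why: Acid-catalysed acetal exchange with methanol (MOM cleavage) frees the C2 phenol, while the benzyl ether, the secondary alcohol and its stereocentre are not affected.

Step 9
Reactants: 13 4-(benzyloxy)-2-[(2R)-2-hydroxytridecyl]-6-methoxyphenol
Product: 14 (2R)-1-[2-(acetyloxy)-5-(benzyloxy)-3-methoxyphenyl]tridecan-2-yl acetate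
Conditions: Ac2O, pyridine, DMAP (cat.), CH2Cl2, 0 °C → rt
Reagents that add atoms: acetic anhydride, CC(=O)OC(C)=O
Why: DMAP-catalysed acylation acetylates both the hindered C2 phenol and the secondary alcohol while C5–O stays masked as its benzyl ether, which fixes the acetylation pattern of the target.

Step 10
Reactants: 14 (2R)-1-[2-(acetyloxy)-5-(benzyloxy)-3-methoxyphenyl]tridecan-2-yl acetate
Product: 15 (2R)-1-[2-(acetyloxy)-5-hydroxy-3-methoxyphenyl]tridecan-2-yl acetate (CNP0300796.1)
Conditions: H2 (1 atm), 10% Pd/C, EtOAc, rt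
Reagents that add atoms: none
Why: Heterogeneous hydrogenolysis of the benzyl aryl ether in a non-nucleophilic solvent releases the C5 phenol, with both acetates inert and no intramolecular acyl-transfer path between the para oxygens.

**Compound list**

1 | 2-hydroxy-3-methoxybenzaldehyde (o-vanillin) | O=Cc1cccc(OC)c1O | starting material
2 | potassium 3-formyl-4-hydroxy-5-methoxyphenyl sulfate | O=Cc1cc(OS(=O)(=O)[O-])cc(OC)c1O.[K+] | intermediate (not isolated)
3 | 2,5-dihydroxy-3-methoxybenzaldehyde | O=Cc1cc(O)cc(OC)c1O | intermediate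
4 | 5-(benzyloxy)-2-hydroxy-3-methoxybenzaldehyde | O=Cc1cc(OCc2ccccc2)cc(OC)c1O | intermediate
5 | 5-(benzyloxy)-3-methoxy-2-(methoxymethoxy)benzaldehyde | O=Cc1cc(OCc2ccccc2)cc(OC)c1OCOC | intermediate
6 | [5-(benzyloxy)-3-methoxy-2-(methoxymethoxy)phenyl]methanol | OCc1cc(OCc2ccccc2)cc(OC)c1OCOC | intermediate
7 | 5-(benzyloxy)-1-(bromomethyl)-3-methoxy-2-(methoxymethoxy)benzene | BrCc1cc(OCc2ccccc2)cc(OC)c1OCOC | intermediate
8 | 2-{[5-(benzyloxy)-3-methoxy-2-(methoxymethoxy)phenyl]methyl}-4,4,5,5-tetramethyl-1,3,2-dioxaborolane | CC1(C)OB(Cc2cc(OCc3ccccc3)cc(OC)c2OCOC)OC1(C)C | intermediate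
9 | 1-iododecane | CCCCCCCCCCI | starting material
10 | lithium {[5-(benzyloxy)-3-methoxy-2-(methoxymethoxy)phenyl]methyl}(ethenyl)(pinacolato)borate | [Li+].C=C[B-]1(Cc2cc(OCc3ccccc3)cc(OC)c2OCOC)OC(C)(C)C(C)(C)O1 | intermediate (not isolated)
11 | 2-{(2R)-1-[5-(benzyloxy)-3-methoxy-2-(methoxymethoxy)phenyl]tridecan-2-yl}-4,4,5,5-tetramethyl-1,3,2-dioxaborolane | CCCCCCCCCCC[C@H](Cc1cc(OCc2ccccc2)cc(OC)c1OCOC)B1OC(C)(C)C(C)(C)O1 | intermediate (not isolated)
12 | (2R)-1-[5-(benzyloxy)-3-methoxy-2-(methoxymethoxy)phenyl]tridecan-2-ol | CCCCCCCCCCC[C@H](Cc1cc(OCc2ccccc2)cc(OC)c1OCOC)O | intermediate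
13 | 4-(benzyloxy)-2-[(2R)-2-hydroxytridecyl]-6-methoxyphenol | CCCCCCCCCCC[C@H](Cc1cc(OCc2ccccc2)cc(OC)c1O)O | intermediate
14 | (2R)-1-[2-(acetyloxy)-5-(benzyloxy)-3-methoxyphenyl]tridecan-2-yl acetate | CCCCCCCCCCC[C@H](Cc1cc(OCc2ccccc2)cc(OC)c1OC(C)=O)OC(C)=O | intermediate
15 | (2R)-1-[2-(acetyloxy)-5-hydroxy-3-methoxyphenyl]tridecan-2-yl acetate (CNP0300796.1) | CCCCCCCCCCC[C@H](Cc1cc(O)cc(OC)c1OC(C)=O)OC(C)=O | target

**Summary and risks**

Total step count: 10. Longest linear sequence: 10 steps (1 → 15); 9 is bought.

Steps most likely to fail: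

Step 7 (proposed new method). The benzylic group may pass directly from boron to nickel (plain cross-coupling instead of the metalate shift), decyl–nickel may lose a β-hydride, or enantiofacial discrimination may be poor with a benzylic migrating group. The fallback sets out from 7 and comes back at 12, forming the same C3′–C4′ bond by known chemistry. Copper-catalysed coupling of 7 with vinylmagnesium bromide (CuI cat., THF, 0 °C) should give 5-(benzyloxy)-3-methoxy-2-(methoxymethoxy)-1-(prop-2-en-1-yl)benzene F1. Epoxidation with mCPBA (NaHCO3-buffered CH2Cl2, 0 °C) should give racemic 2-{[5-(benzyloxy)-3-methoxy-2-(methoxymethoxy)phenyl]methyl}oxirane F2. Jacobsen hydrolytic kinetic resolution with (S,S)-(salen)Co(III)OAc and 0.55 equiv water should leave (2S)-2-{[5-(benzyloxy)-3-methoxy-2-(methoxymethoxy)phenyl]methyl}oxirane F3. Opening of F3 at its terminal carbon with decylmagnesium bromide and catalytic CuI (THF, −30 °C) should give 12 with the stereocentre untouched.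

Step 1. Conversion in the Elbs oxidation may be low, and the hydroquinone may be over-oxidised under alkaline persulfate. The fallback sets out from 1 and comes back at 5. Bromination of 1 (Br2, NaOAc, AcOH, rt) para to the hydroxyl should give 5-bromo-2-hydroxy-3-methoxybenzaldehyde F4. MOM protection (MOMCl, i-Pr2NEt, CH2Cl2) should give 5-bromo-3-methoxy-2-(methoxymethoxy)benzaldehyde F5. Miyaura borylation (B2pin2, Pd(dppf)Cl2, KOAc, dioxane, 85 °C) should give 3-methoxy-2-(methoxymethoxy)-5-(4,4,5,5-tetramethyl-1,3,2-dioxaborolan-2-yl)benzaldehyde F6. Mild oxidation with sodium perborate (THF/H2O, rt) should give 5-hydroxy-3-methoxy-2-(methoxymethoxy)benzaldehyde F7, which is benzylated (BnBr, K2CO3, DMF) to 5.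

Step 6. The benzyl–palladium intermediate may homocouple to the bibenzyl, and the electron-rich bromide may decompose before it is borylated. The fallback sets out from 5 and comes back at 8, avoiding any benzylic halide. Condensation of 5 with tosylhydrazide (MeOH, rt) should give N′-{(E)-[5-(benzyloxy)-3-methoxy-2-(methoxymethoxy)phenyl]methylidene}-4-methylbenzenesulfonohydrazide F8. Its sodium salt (NaH, toluene), heated with pinacolborane at 110 °C, should give 8 by metal-free reductive borylation through the aryldiazomethane (B–H insertion by 1,2-hydride shift with loss of N2).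

Further compounds
F1 | step 7 | 5-(benzyloxy)-3-methoxy-2-(methoxymethoxy)-1-(prop-2-en-1-yl)benzene | C=CCc1cc(OCc2ccccc2)cc(OC)c1OCOC
F2 | step 7 | rac-2-{[5-(benzyloxy)-3-methoxy-2-(methoxymethoxy)phenyl]methyl}oxirane | C(C1CO1)c1cc(OCc2ccccc2)cc(OC)c1OCOC
F3 | step 7 | (2S)-2-{[5-(benzyloxy)-3-methoxy-2-(methoxymethoxy)phenyl]methyl}oxirane | C1[C@H](Cc2cc(OCc3ccccc3)cc(OC)c2OCOC)O1
F4 | step 1 | 5-bromo-2-hydroxy-3-methoxybenzaldehyde | O=Cc1cc(Br)cc(OC)c1O
F5 | step 1 | 5-bromo-3-methoxy-2-(methoxymethoxy)benzaldehyde | O=Cc1cc(Br)cc(OC)c1OCOC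
F6 | step 1 | 3-methoxy-2-(methoxymethoxy)-5-(4,4,5,5-tetramethyl-1,3,2-dioxaborolan-2-yl)benzaldehyde | O=Cc1cc(B2OC(C)(C)C(C)(C)O2)cc(OC)c1OCOC
F7 | step 1 | 5-hydroxy-3-methoxy-2-(methoxymethoxy)benzaldehyde | O=Cc1cc(O)cc(OC)c1OCOC
F8 | step 6 | N′-{(E)-[5-(benzyloxy)-3-methoxy-2-(methoxymethoxy)phenyl]methylidene}-4-methylbenzenesulfonohydrazide | Cc1ccc(cc1)S(=O)(=O)N/N=C/c1cc(OCc2ccccc2)cc(OC)c1OCOC
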